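**Strategy.** The chromane is opened by a retro-hetero-Diels–Alder cut to an o-quinone methide and (−)-β-caryophyllene (caryophyllane numbering: C8 carries the methylene, C4 the oxygen and methyl, C5 the chromane CH2, C1 and C9 the ring fusion). The nine-membered ring is traced through its C8 ketone to an eleven-membered allylic β-keto lactone. The key step exploits the 1,5-relationship between C8 and the (E)-C4=C5 olefin of that ring: zerovalent palladium ionises the C6–O bond, CO2 is lost and the C7 enolate closes on C6, so the lactone contracts by two atoms to the (E)-cyclononenone. C1 comes from an enantioselective [2+2] photocycloaddition; C9 is set by equilibration, C4 and C5 in the final cycloaddition.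

Key step: step 7

Remark on the chemistry: the quinone methide is assumed to reach both faces of the C4=C5 bond of 15. The target (4S,5R) is the adduct on the face opposite to the one opened in the common (4R,5R)-epoxide of 15, so step 11 is planned with a chromatographic separation of two face isomers.

Step 1
Reactants: 1 cyclohex-2-en-1-one; 2 2-methylpropene
Product: 3 (1R,6R)-7,7-dimethylbicyclo[4.2.0]octan-2-one (cis-fused)
Conditions: hν (366 nm), AlBr3-activated chiral oxazaborolidine (50 mol %, the antipode that delivers 6R), 2 in excess, CH2Cl2, −78 °C; then basic Al2O3, rt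
Reagents that add atoms: none
Why: Lewis-acid-catalysed enantioselective enone–alkene [2+2] photocycloaddition, in which the AlBr3-bound enone is excited selectively and the oxazaborolidine shields one face, so the β-carbon (later C1) should be set as R with head-to-tail regiochemistry (CMe2 next to the β-carbon), while alumina converges the epimerisable α-carbon on the cis ring fusion.

Step 2
Reactants: 3 (1R,6R)-7,7-dimethylbicyclo[4.2.0]octan-2-one
Product: 5 (1R,2R)-3,3-dimethyl-2-(3-oxopropyl)cyclobutane-1-carboxylic acid, via silyl enol ether 4 (not isolated)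
Conditions: LiN(i-Pr)2, THF, −78 °C, then Me3SiCl; O3, CH2Cl2, −78 °C, then Me2S; aqueous work-up
Reagents that add atoms: ozone, O=[O+][O-]; chlorotrimethylsilane, C[Si](C)(C)Cl (silicon only in 4)
Why: Kinetic deprotonation at the CH2 flank rather than at the cyclobutane methine gives enol ether 4, and silyl enol ether ozonolysis cleaves the C8–C4 bond to the C8 acid (after hydrolysis of the silyl ester) and the C4 aldehyde without touching either stereocentre.

Step 3
Reactants: 5 (1R,2R)-3,3-dimethyl-2-(3-oxopropyl)cyclobutane-1-carboxylic acid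
Product: 6 (1R,2R)-2-(but-3-yn-1-yl)-3,3-dimethylcyclobutane-1-carboxylic acid
Conditions: dimethyl (1-diazo-2-oxopropyl)phosphonate, K2CO3 (3 equiv), MeOH, 0 °C → rt
Reagents that add atoms: dimethyl (1-diazo-2-oxopropyl)phosphonate, CC(=O)C(=[N+]=[N-])P(=O)(OC)OC
Why: Ohira–Bestmann (Seyferth–Gilbert) homologation turns the aldehyde into the terminal alkyne C4≡C5 under carbonate conditions in which the acid is protected as its carboxylate and no stereocentre is at risk.

Step 4
Reactants: 6 (1R,2R)-2-(but-3-yn-1-yl)-3,3-dimethylcyclobutane-1-carboxylic acid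
Product: 8 (1R,2R)-2-[(E)-5-hydroxy-3-methylpent-3-en-1-yl]-3,3-dimethylcyclobutane-1-carboxylic acid, via alkenylalane 7 (not isolated)
Conditions: AlMe3 (4 equiv), Cp2ZrCl2 (25 mol %), CH2Cl2, 0 °C → rt; then (CH2O)n, THF, rt; aq. HCl
Reagents that add atoms: trimethylaluminium, C[Al](C)C; paraformaldehyde (as formaldehyde), C=O
Why: Negishi zirconium-catalysed carboalumination adds CH3 and Al syn across the alkyne with CH3 on C4 (the acid rides along as its aluminium carboxylate), and hydroxymethylation of the alkenylalane with retention should fix the (E)-C4=C5 geometry.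

Step 5
Reactants: 8 (1R,2R)-2-[(E)-5-hydroxy-3-methylpent-3-en-1-yl]-3,3-dimethylcyclobutane-1-carboxylic acid
Product: 10 tert-butyl 3-{(1R,2R)-2-[(E)-5-hydroxy-3-methylpent-3-en-1-yl]-3,3-dimethylcyclobutyl}-3-oxopropanoate, via acyl imidazolide 9 (not isolated)
Conditions: CDI (1.05 equiv), THF, rt; then Mg(O2CCH2CO2t-Bu)2, THF, rt → 45 °C; aq. HCl work-up
Reagents that add atoms: magnesium bis(3-tert-butoxy-3-oxopropanoate), CC(C)(C)OC(=O)CC(=O)[O-].CC(C)(C)OC(=O)CC(=O)[O-].[Mg+2]; 1,1'-carbonyldiimidazole, O=C(n1ccnc1)n1ccnc1 (imidazolyl only in 9)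
Why: Masamune–Claisen condensation, in which the acid is activated much faster than the primary alcohol and the acyl imidazolide is C-acylated by the magnesium malonate half-ester, which then decarboxylates to the β-keto ester.

Step 6
Reactants: 10 tert-butyl 3-{(1R,2R)-2-[(E)-5-hydroxy-3-methylpent-3-en-1-yl]-3,3-dimethylcyclobutyl}-3-oxopropanoate
Product: 12 (1R,11R,7E)-8,12,12-trimethyl-5-oxabicyclo[9.2.0]tridec-7-ene-2,4-dione, via acylketene 11 (not isolated)
Conditions: PhMe, 110 °C, slow addition to high dilution (ca. 1 mM), t-BuOH distilled off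
Reagents that add atoms: none
Why: Thermolysis of the tert-butyl β-keto ester expels tert-butanol to give acylketene 11, which the allylic hydroxyl should trap intramolecularly (acylketene macrolactonisation) to close the eleven-membered β-keto lactone, helped by the cis-disposed arms on the cyclobutane.

Step 7
Reactants: 12 (1R,11R,7E)-8,12,12-trimethyl-5-oxabicyclo[9.2.0]tridec-7-ene-2,4-dione
Product: 13 (1R,9R,4E)-4,11,11-trimethylbicyclo[7.2.0]undec-4-en-8-one (cis-fused)
Conditions: Pd(PPh3)4 (10 mol %), PhMe, 40 °C, 2 mM
Reagents that add atoms: none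
Why: Zerovalent palladium ionises the allylic C6–O bond of 12 to a π-allyl palladium carboxylate ion pair, the β-keto carboxylate loses CO2, and the resulting palladium enolate forms the C7–C6 bond, so the –C(=O)–O– link is excised and the eleven-membered lactone contracts to the nine-membered carbocycle. The closest known reaction is the palladium-catalysed decarboxylative allylation of allyl β-keto esters (palladium-catalysed Carroll reaction), which for allylic esters of the geranyl type is known to give the linear product with the olefin geometry retained. The one ring formed is closed by attack of C7 at the unsubstituted allyl terminus C6 (endo with respect to the allyl unit, nine-membered) rather than at the fully substituted terminus C4 (exo, seven-membered with a vinyl group). No stereocentre is created: C1 is untouched, C9 is corrected in step 8, and the (E)-geometry of C4=C5 should be carried over because the syn π-allyl complex cannot isomerise without σ-bonding at C4. The step needs regioselectivity for C6 and ring closure faster than allyl transfer between molecules; the bias of palladium against the quaternary terminus, the tight ion pair in a non-polar solvent at high dilution and the cis arms of the cyclobutane should secure both.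

Step 8
Reactants: 13 (1R,9R,4E)-4,11,11-trimethylbicyclo[7.2.0]undec-4-en-8-one
Product: 15 (−)-β-caryophyllene, via trans-fused ketone 14 (not isolated)
Conditions: KOt-Bu (0.2 equiv), t-BuOH/THF, rt; then Ph3PCH3Br, KOt-Bu, THF, 0 °C → rt
Reagents that add atoms: methyltriphenylphosphonium bromide, C[P+](c1ccccc1)(c1ccccc1)c1ccccc1.[Br-]
Why: Enolate equilibration should converge on the more stable trans-fused ketone 14 (C9 becomes S under thermodynamic control relative to the fixed C1), and Wittig methylenation then installs the C8 methylene without touching the trisubstituted olefin.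

Step 9
Reactants: 16 phloroglucinol; 17 2-methylpropanoyl chloride
Product: 18 2-methyl-1-(2,4,6-trihydroxyphenyl)propan-1-one
Conditions: AlCl3, PhNO2, 80 °C; aq. HCl
Reagents that add atoms: none
Why: Friedel–Crafts C-acylation of the electron-rich arene should stop at the mono-ketone because the chelated product is deactivated.

Step 10
Reactants: 18 2-methyl-1-(2,4,6-trihydroxyphenyl)propan-1-one
Product: 19 3,5-dihydroxy-4,6,6-trimethyl-2-(2-methylpropanoyl)cyclohexa-2,4-dien-1-one (norflavesone)
Conditions: NaOMe, MeI (3 equiv), MeOH, 0 °C → rt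
Reagents that add atoms: iodomethane, CI
Why: Dearomatising C-methylation of the phloroglucinol anion (two methyl groups on one ring carbon, one on the other) gives the gem-dimethyl triketone enol; no stereocentre is formed.

Step 11
Reactants: 15 (−)-β-caryophyllene; 19 norflavesone
Product: 21 target (4S,5R adduct), via o-quinone methide 20 (not isolated)
Conditions: PhI(OAc)2 (1.1 equiv), TEMPO (20 mol %), THF, −78 °C → rt
Reagents that add atoms: none
Why: Oxidation of the methyl-bearing enol generates o-quinone methide 20, which should undergo an inverse-electron-demand hetero-Diels–Alder reaction with the strained endocyclic (E)-olefin of 15 (O to the more substituted C4, CH2 to C5), the suprafacial addition setting C4 and C5 together with CH3 and H anti, while the face is decided by the conformer of 15 that reacts, so the (4S,5R) target is expected together with its (4R,5S) face isomer and is separated by chromatography.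

**Compound list**

1 | cyclohex-2-en-1-one | O=C1C=CCCC1 | starting material
2 | 2-methylpropene | CC(C)=C | starting material
3 | (1R,6R)-7,7-dimethylbicyclo[4.2.0]octan-2-one | O=C1CCC[C@@H]2[C@H]1CC2(C)C | intermediate
4 | 7,7-dimethyl-2-(trimethylsilyloxy)bicyclo[4.2.0]oct-2-ene, stereocentres as in 3 (not isolated) | C[Si](C)(C)OC1=CCC[C@@H]2[C@H]1CC2(C)C | intermediate
5 | (1R,2R)-3,3-dimethyl-2-(3-oxopropyl)cyclobutane-1-carboxylic acid | O=CCC[C@@H]1[C@H](C(=O)O)CC1(C)C | intermediate
6 | (1R,2R)-2-(but-3-yn-1-yl)-3,3-dimethylcyclobutane-1-carboxylic acid | C#CCC[C@@H]1[C@H](C(=O)O)CC1(C)C | intermediate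
7 | dimethylaluminium (1R,2R)-2-[(E)-4-(dimethylalumanyl)-3-methylbut-3-en-1-yl]-3,3-dimethylcyclobutane-1-carboxylate (not isolated) | C[Al](C)/C=C(\C)CC[C@@H]1[C@H](C(=O)O[Al](C)C)CC1(C)C | intermediate
8 | (1R,2R)-2-[(E)-5-hydroxy-3-methylpent-3-en-1-yl]-3,3-dimethylcyclobutane-1-carboxylic acid | OC/C=C(\C)CC[C@@H]1[C@H](C(=O)O)CC1(C)C | intermediate
9 | acyl imidazolide of 8 (not isolated) | OC/C=C(\C)CC[C@@H]1[C@H](C(=O)n2ccnc2)CC1(C)C | intermediate
10 | tert-butyl 3-{(1R,2R)-2-[(E)-5-hydroxy-3-methylpent-3-en-1-yl]-3,3-dimethylcyclobutyl}-3-oxopropanoate | OC/C=C(\C)CC[C@@H]1[C@H](C(=O)CC(=O)OC(C)(C)C)CC1(C)C | intermediate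
11 | acylketene from 10 (not isolated) | OC/C=C(\C)CC[C@@H]1[C@H](C(=O)C=C=O)CC1(C)C | intermediate
12 | (1R,11R,7E)-8,12,12-trimethyl-5-oxabicyclo[9.2.0]tridec-7-ene-2,4-dione | O=C1CC(=O)OC/C=C(\C)CC[C@@H]2[C@H]1CC2(C)C | intermediate
13 | (1R,9R,4E)-4,11,11-trimethylbicyclo[7.2.0]undec-4-en-8-one (cis-fused) | O=C1CC/C=C(\C)CC[C@@H]2[C@H]1CC2(C)C | intermediate
14 | (1R,9S,4E)-4,11,11-trimethylbicyclo[7.2.0]undec-4-en-8-one (trans-fused, not isolated) | O=C1CC/C=C(\C)CC[C@@H]2[C@@H]1CC2(C)C | intermediate
15 | (−)-β-caryophyllene, (1R,9S,4E)-4,11,11-trimethyl-8-methylidenebicyclo[7.2.0]undec-4-ene | C=C1CC/C=C(\C)CC[C@@H]2[C@@H]1CC2(C)C | intermediate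
16 | phloroglucinol (benzene-1,3,5-triol) | Oc1cc(O)cc(O)c1 | starting material
17 | 2-methylpropanoyl chloride | CC(C)C(Cl)=O | starting material
18 | 2-methyl-1-(2,4,6-trihydroxyphenyl)propan-1-one | CC(C)C(=O)c1c(O)cc(O)cc1O | intermediate
19 | norflavesone, 3,5-dihydroxy-4,6,6-trimethyl-2-(2-methylpropanoyl)cyclohexa-2,4-dien-1-one | CC1=C(O)C(C)(C)C(=O)C(C(=O)C(C)C)=C1O | intermediate
20 | 5-hydroxy-2,2-dimethyl-6-methylidene-4-(2-methylpropanoyl)cyclohex-4-ene-1,3-dione (o-quinone methide, not isolated) | C=C1C(=O)C(C)(C)C(=O)C(C(=O)C(C)C)=C1O | intermediate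
21 | target: dihydropyran-fused adduct of 15 and 20, O on C4 and CH2 on C5, (1R,4S,5R,9S) in caryophyllane numbering | C=C1CC[C@@H]2CC3=C(O[C@@]2(C)CC[C@@H]2[C@@H]1CC2(C)C)C(C)(C)C(=O)C(C(=O)C(C)C)=C3O | target

**Step count.** Total: 11 steps. Longest linear sequence: 9 steps (steps 1–8 and 11).

**Steps most likely to fail**

Step 7. The palladium enolate may be passed between molecules faster than it closes the strained (E)-cyclononene (oligomerisation), may attack the quaternary terminus C4 to give a seven-membered ring, or may be protonated with loss of the allyl unit as a diene. The fallback sets out from 10 and forms the ring directly with a soft nucleophile. The allylic alcohol is converted into the methyl carbonate F1 (ClCO2Me, pyridine, CH2Cl2, 0 °C). Pd(PPh3)4 in THF at high dilution and 60 °C then ionises the carbonate, the released methoxide deprotonates the β-keto ester, and its stabilised anion closes on C6 in an intramolecular Tsuji–Trost alkylation to the nine-membered β-keto ester F2 (mixture of C7 epimers). Heating F2 in wet DMSO at 130 °C removes the tert-butoxycarbonyl group, and the route is rejoined at 13.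

Step 11. Facial selectivity may be poor: the quinone methide may add mainly to the other face of C4=C5, through the more populated conformers of 15, which would leave the target as the minor isomer. The fallback sets out from 18 and puts the face under catalyst control. Two C-methylations (NaOMe, MeI 2 equiv, MeOH) give the gem-dimethyl triketone lacking the ring methyl, 3,5-dihydroxy-6,6-dimethyl-2-(2-methylpropanoyl)cyclohexa-2,4-dien-1-one F3. Knoevenagel condensation of F3 with paraformaldehyde in the presence of 15 and a chiral phosphoric acid (TRIP, either antipode, PhMe, rt) generates 20 bound to the chiral acid, so that the catalyst rather than the conformer population of 15 chooses the face. The route is rejoined at 21.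

Step 6. Capture of the acylketene by a second molecule (cyclic dimer and oligomers) may outrun closure of the eleven-membered ring. The fallback sets out from 10 and closes the ring at the alkyl–oxygen bond instead of the acyl–oxygen bond. Appel bromination (CBr4, PPh3, CH2Cl2, 0 °C) gives the allylic bromide F4, and CF3CO2H in CH2Cl2 at 0 °C cleaves the tert-butyl ester to the β-keto acid F5. The caesium carboxylate of F5 (Cs2CO3, DMF, high dilution, rt) then displaces the primary allylic bromide at C6, and the route is rejoined at 12.

Further compounds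
F1 | step 7 | tert-butyl 3-{(1R,2R)-2-[(E)-5-(methoxycarbonyloxy)-3-methylpent-3-en-1-yl]-3,3-dimethylcyclobutyl}-3-oxopropanoate | COC(=O)OC/C=C(\C)CC[C@@H]1[C@H](C(=O)CC(=O)OC(C)(C)C)CC1(C)C
F2 | step 7 | tert-butyl (1R,9R,4E)-4,11,11-trimethyl-8-oxobicyclo[7.2.0]undec-4-ene-7-carboxylate (C7 epimers) | O=C1C(C(=O)OC(C)(C)C)C/C=C(\C)CC[C@@H]2[C@H]1CC2(C)C
F3 | step 11 | 3,5-dihydroxy-6,6-dimethyl-2-(2-methylpropanoyl)cyclohexa-2,4-dien-1-one | CC(C)C(=O)C1=C(O)C=C(O)C(C)(C)C1=O
F4 | step 6 | tert-butyl 3-{(1R,2R)-2-[(E)-5-bromo-3-methylpent-3-en-1-yl]-3,3-dimethylcyclobutyl}-3-oxopropanoate | BrC/C=C(\C)CC[C@@H]1[C@H](C(=O)CC(=O)OC(C)(C)C)CC1(C)C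
F5 | step 6 | 3-{(1R,2R)-2-[(E)-5-bromo-3-methylpent-3-en-1-yl]-3,3-dimethylcyclobutyl}-3-oxopropanoic acid | BrC/C=C(\C)CC[C@@H]1[C@H](C(=O)CC(=O)O)CC1(C)C
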